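**Strategy.** The 3',5',6'-trihydroxycyclohexane ring (carotenoid numbering, primed atoms) hides acetylacetone: C2', C3', C4', C5' and the C5' methyl are its five carbons, while C1' and C6' are the two carbons of a tetrasubstituted silyl enol ether. A de Mayo reaction (photochemical [2+2] addition of the diketone enol across the enol ether, then strain-driven retro-aldol opening of the cyclobutanol) forms C1'–C2' and C5'–C6' in one operation and gives an acyclic 1,5-diketone; aldol closure and directed reduction build the ring. The racemate is resolved: one antipode becomes the triol end group, the other, after excision and re-installation of the C6 substituent, the 3,6-epoxy end group. Two Wittig olefinations with the C10 dialdehyde finish the polyene.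

Key step: step 3

Remarks on the chemistry (assumptions):
- Positions are given in carotenoid numbering (ring C1–C6, chain C7–C15). Primed numbers belong to the half with the trihydroxy ring, unprimed numbers to the half with the 3,6-epoxy ring.
- Compounds 5, 6 and 7 are racemic. The SMILES of 7 shows the enantiomer that is carried on to 8.
- Compounds 1, 4, 12, 22 and 29 are taken as commercial.

**Route**

Step 1
Reactants: 1 methyl 2,2-dimethoxyacetate
Product: 2 1,1-dimethoxy-3-methylbutan-2-one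
Conditions: i-PrMgCl (1.05 equiv), THF, −78 °C; aq. NH4Cl
Reagents that add atoms: isopropylmagnesium chloride, CC(C)[Mg]Cl
Why: Grignard ketone synthesis, in which the chelated tetrahedral magnesium alkoxide of the α,α-dialkoxy ester should persist at low temperature so that addition stops at the ketone.

Step 2
Reactants: 2 1,1-dimethoxy-3-methylbutan-2-one
Product: 3 tert-butyl[(1,1-dimethoxy-3-methylbut-2-en-2-yl)oxy]dimethylsilane
Conditions: TBSOTf, Et3N, CH2Cl2, 0 °C → rt
Reagents that add atoms: tert-butyldimethylsilyl trifluoromethanesulfonate, CC(C)(C)[Si](C)(C)OS(=O)(=O)C(F)(F)F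
Why: Soft enolisation and O-silylation (silyl enol ether formation) should occur at the isopropyl methine, the only enolisable position apart from the poorly acidic acetal C–H, and give the tetrasubstituted enol ether.

Step 3
Reactants: 3 tert-butyl[(1,1-dimethoxy-3-methylbut-2-en-2-yl)oxy]dimethylsilane; 4 pentane-2,4-dione
Product: 6 rac-3-[(tert-butyldimethylsilyl)oxy]-3-(dimethoxymethyl)-4,4-dimethylheptane-2,6-dione, via cyclobutanol photoadduct 5 (not isolated)
Conditions: hν (300 nm), 3 (2.5 equiv), MeCN, degassed, 15 °C, stopped at partial conversion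
Reagents that add atoms: none
Why: De Mayo reaction: the hydrogen-bonded enol of 4 is excited and adds across the electron-rich C=C of 3 in a [2+2] photocycloaddition through a 1,4-biradical (first bond from the unsubstituted enol carbon, C2', to the dimethyl-substituted alkene carbon, C1', leaving a silyloxy-stabilised radical at C6'; second bond C5'–C6'), and the β-hydroxy-ketone cyclobutanol 5 then opens by retro-aldol cleavage of the former enol C2'–C5' bond, driven by release of cyclobutane strain, to diketone 6. The closest known reactions are de Mayo additions of β-diketone enols to enol ethers and enol esters and enone photocycloadditions to tetrasubstituted donor alkenes. The only ring closed is the transient cyclobutane, formed by radical–radical recombination of the 1,4-biradical and not retained. The one new stereocentre that survives, C6', is formed without control, so 6 is racemic, and both antipodes are used later. The step needs head-to-tail regioselectivity (oxygen-bearing alkene carbon to the enol carbinol carbon), which the donor oxygen on C6' should secure as in enone–enol ether photocycloadditions, and selective excitation of the diketone enol, which is secured because 3 is transparent at 300 nm. The vicinal fully substituted carbons C5' and C6' and the quaternary C1' are thus joined by radical recombination, which tolerates congestion better than ionic bond formation.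

Step 4
Reactants: 6 rac-3-[(tert-butyldimethylsilyl)oxy]-3-(dimethoxymethyl)-4,4-dimethylheptane-2,6-dione
Product: 7 rac-(3S,4S)-4-[(tert-butyldimethylsilyl)oxy]-4-(dimethoxymethyl)-3-hydroxy-3,5,5-trimethylcyclohexan-1-one
Conditions: DL-proline (0.3 equiv), DMSO, 30 °C
Reagents that add atoms: none
Why: Intramolecular enamine aldol addition (Hajos–Parrish type, 6-enolexo) in which only the unhindered C3' ketone forms an enamine and its methyl carbon C4' attacks the α-silyloxy ketone C5' through a chair with the C5' methyl equatorial, the C6'–O bond anti to the carbonyl (Cornforth-type dipole minimisation) and the bulky acetal arm anti to the nucleophile, which should give the ketol with the C5' and C6' oxygens trans, racemic proline being used so that both enantiomers of 6 react alike.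

Step 5
Reactants: 7 rac-(3S,4S)-4-[(tert-butyldimethylsilyl)oxy]-4-(dimethoxymethyl)-3-hydroxy-3,5,5-trimethylcyclohexan-1-one
Product: 8 (1S,3R,6S)-6-[(tert-butyldimethylsilyl)oxy]-6-(dimethoxymethyl)-1,5,5-trimethylcyclohexane-1,3-diol; 9 (1R,3S,6R)-6-[(tert-butyldimethylsilyl)oxy]-6-(dimethoxymethyl)-1,5,5-trimethylcyclohexane-1,3-diol (the enantiomer of 8, separated from it by preparative chiral SFC)
Conditions: Me4NBH(OAc)3, MeCN/AcOH (1:1), −30 °C; then preparative SFC on an amylose tris(3,5-dimethylphenylcarbamate) phase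
Reagents that add atoms: none
Why: Evans–Saksena reduction in which the axial C5' hydroxyl binds the triacetoxyborohydride and delivers hydride to C3' from its own face, setting the 3'-hydroxyl anti to the 5'-hydroxyl, after which chromatography on a chiral phase supplies both antipodes, each of which the route needs.

Step 6
Reactants: 8 (1S,3R,6S)-6-[(tert-butyldimethylsilyl)oxy]-6-(dimethoxymethyl)-1,5,5-trimethylcyclohexane-1,3-diol
Product: 10 (1S,2S,4R)-1-[(tert-butyldimethylsilyl)oxy]-2,4-dihydroxy-2,6,6-trimethylcyclohexane-1-carbaldehyde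
Conditions: CF3CO2H, H2O, CH2Cl2, 0 °C → rt
Reagents that add atoms: water, O
Why: Acid-catalysed hydrolysis of the dimethyl acetal to the aldehyde, which should leave the hindered tertiary silyl ether and the stereocentres untouched.

Step 7
Reactants: 10 (1S,2S,4R)-1-[(tert-butyldimethylsilyl)oxy]-2,4-dihydroxy-2,6,6-trimethylcyclohexane-1-carbaldehyde
Product: 11 (1S,2S,4R)-1-[(tert-butyldimethylsilyl)oxy]-2,6,6-trimethyl-2,4-bis[(triethylsilyl)oxy]cyclohexane-1-carbaldehyde
Conditions: TESOTf, 2,6-lutidine, CH2Cl2, −78 → 0 °C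
Reagents that add atoms: triethylsilyl trifluoromethanesulfonate, CC[Si](CC)(CC)OS(=O)(=O)C(F)(F)F
Why: Silylation of the secondary and the tertiary alcohol with a silyl triflate, which blocks retro-aldol cleavage of the β-hydroxy aldehyde under the basic conditions of the next step.

Step 8
Reactants: 11 (1S,2S,4R)-1-[(tert-butyldimethylsilyl)oxy]-2,6,6-trimethyl-2,4-bis[(triethylsilyl)oxy]cyclohexane-1-carbaldehyde; 12 ethyl (2E)-4-(diethoxyphosphoryl)-3-methylbut-2-enoate
Product: 13 ethyl (2E,4E)-5-{(1S,2S,4R)-1-[(tert-butyldimethylsilyl)oxy]-2,6,6-trimethyl-2,4-bis[(triethylsilyl)oxy]cyclohexyl}-3-methylpenta-2,4-dienoate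
Conditions: 12, LiN(SiMe3)2, THF, −78 °C; then 11, −78 °C → rt
Reagents that add atoms: none
Why: Horner–Wadsworth–Emmons olefination of the non-enolisable aldehyde with the vinylogous phosphonate anion, which should give the (E)-C7'=C8' alkene and the thermodynamically preferred (E)-C9'=C10' geometry.

Step 9
Reactants: 13 ethyl (2E,4E)-5-{(1S,2S,4R)-1-[(tert-butyldimethylsilyl)oxy]-2,6,6-trimethyl-2,4-bis[(triethylsilyl)oxy]cyclohexyl}-3-methylpenta-2,4-dienoate
Product: 14 (2E,4E)-5-{(1S,2S,4R)-1-[(tert-butyldimethylsilyl)oxy]-2,6,6-trimethyl-2,4-bis[(triethylsilyl)oxy]cyclohexyl}-3-methylpenta-2,4-dien-1-ol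
Conditions: i-Bu2AlH, CH2Cl2, −78 °C
Reagents that add atoms: none
Why: 1,2-Reduction of the conjugated ester to the allylic alcohol with a dialkylaluminium hydride, which leaves the silyl ethers and the diene intact.

Step 10
Reactants: 14 (2E,4E)-5-{(1S,2S,4R)-1-[(tert-butyldimethylsilyl)oxy]-2,6,6-trimethyl-2,4-bis[(triethylsilyl)oxy]cyclohexyl}-3-methylpenta-2,4-dien-1-ol
Product: 16 [(2E,4E)-5-{(1S,2S,4R)-1-[(tert-butyldimethylsilyl)oxy]-2,6,6-trimethyl-2,4-bis[(triethylsilyl)oxy]cyclohexyl}-3-methylpenta-2,4-dien-1-yl]triphenylphosphonium bromide, via allylic bromide 15 (not isolated)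
Conditions: CBr4, PPh3, CH2Cl2, −20 °C; then PPh3, rt
Reagents that add atoms: carbon tetrabromide, BrC(Br)(Br)Br; triphenylphosphine, c1ccc(cc1)P(c1ccccc1)c1ccccc1
Why: Appel bromination of the primary allylic alcohol under neutral conditions followed by SN2 quaternisation of triphenylphosphine in the same flask, which avoids the acid that would ionise the tertiary allylic C6' silyl ether.

Step 11
Reactants: 9 (1R,3S,6R)-6-[(tert-butyldimethylsilyl)oxy]-6-(dimethoxymethyl)-1,5,5-trimethylcyclohexane-1,3-diol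
Product: 17 (1R,2R,4S)-1-(dimethoxymethyl)-2,6,6-trimethylcyclohexane-1,2,4-triol
Conditions: Bu4NF, THF, rt → 50 °C
Reagents that add atoms: none
Why: Fluoride-mediated cleavage of the tertiary silyl ether, which frees the C6 hydroxyl needed for the oxidative excision that follows.

Step 12
Reactants: 17 (1R,2R,4S)-1-(dimethoxymethyl)-2,6,6-trimethylcyclohexane-1,2,4-triol
Product: 19 (2R,4S)-2,4-dihydroxy-2,6,6-trimethylcyclohexan-1-one, via α-hydroxy aldehyde 18 (not isolated)
Conditions: H5IO6, THF/H2O, rt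
Reagents that add atoms: none
Why: Acidic hydrolysis of the acetal and periodate cleavage (Malaprade reaction) of the resulting α-hydroxy aldehyde excise C7 and turn C6 into a ketone, while the trans ditertiary 5,6-diol should be cleaved much more slowly.

Step 13
Reactants: 19 (2R,4S)-2,4-dihydroxy-2,6,6-trimethylcyclohexan-1-one
Product: 20 (1S,3R)-3-hydroxy-3,5,5-trimethyl-4-oxocyclohexyl 4-methylbenzenesulfonate
Conditions: TsCl, pyridine, DMAP (cat.), CH2Cl2, 0 °C
Reagents that add atoms: 4-methylbenzenesulfonyl chloride, Cc1ccc(cc1)S(=O)(=O)Cl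
Why: Selective sulfonylation of the unhindered secondary alcohol in the presence of the tertiary α-ketol hydroxyl.

Step 14
Reactants: 20 (1S,3R)-3-hydroxy-3,5,5-trimethyl-4-oxocyclohexyl 4-methylbenzenesulfonate
Product: 21 (1S,3R)-3,5,5-trimethyl-4-oxo-3-[(triethylsilyl)oxy]cyclohexyl 4-methylbenzenesulfonate
Conditions: TESOTf, 2,6-lutidine, CH2Cl2, −40 → 0 °C
Reagents that add atoms: triethylsilyl trifluoromethanesulfonate, CC[Si](CC)(CC)OS(=O)(=O)C(F)(F)F
Why: Silylation of the tertiary alcohol with a silyl triflate, so that no C5 alkoxide can later trigger Grob fragmentation of the 1,3-related sulfonate.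

Step 15
Reactants: 22 (2E)-3-methylpent-2-en-4-yn-1-ol
Product: 23 (2E,4E)-3-methyl-5-(tributylstannyl)penta-2,4-dien-1-ol
Conditions: Bu3SnH, PdCl2(PPh3)2 (2 mol %), THF, 0 °C
Reagents that add atoms: tributylstannane, CCCC[SnH](CCCC)CCCC
Why: Palladium-catalysed syn hydrostannation of the terminal alkyne, which should place tin mainly at the terminal carbon and give the (E)-alkenylstannane, the internal regioisomer being removed by chromatography.

Step 16
Reactants: 21 (1S,3R)-3,5,5-trimethyl-4-oxo-3-[(triethylsilyl)oxy]cyclohexyl 4-methylbenzenesulfonate; 23 (2E,4E)-3-methyl-5-(tributylstannyl)penta-2,4-dien-1-ol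
Product: 26 (2E,4E)-3-methyl-5-{(1S,4R,6R)-2,2,6-trimethyl-6-[(triethylsilyl)oxy]-7-oxabicyclo[2.2.1]heptan-1-yl}penta-2,4-dien-1-ol, via dienyllithium 24 (not isolated), via lithium alkoxide 25 (not isolated)
Conditions: 23, MeLi (2 equiv per 23), THF, −78 → −40 °C; then 21, −78 °C; then DMPU, −78 → 40 °C
Reagents that add atoms: none
Why: Tin–lithium exchange gives the dienyllithium, which should add to the non-enolisable ketone along the axial trajectory anti to the axial C5 silyloxy group (1,2-addition, equatorial approach being blocked by the axial substituents on both α-carbons), and the resulting C6 alkoxide, trans to the C3 sulfonate, then displaces it with inversion through a boat (intramolecular Williamson etherification) to close the 7-oxabicyclo[2.2.1]heptane with the C5 oxygen syn to the bridge.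

Step 17
Reactants: 26 (2E,4E)-3-methyl-5-{(1S,4R,6R)-2,2,6-trimethyl-6-[(triethylsilyl)oxy]-7-oxabicyclo[2.2.1]heptan-1-yl}penta-2,4-dien-1-ol
Product: 28 [(2E,4E)-3-methyl-5-{(1S,4R,6R)-2,2,6-trimethyl-6-[(triethylsilyl)oxy]-7-oxabicyclo[2.2.1]heptan-1-yl}penta-2,4-dien-1-yl]triphenylphosphonium bromide, via allylic bromide 27 (not isolated)
Conditions: CBr4, PPh3, CH2Cl2, −20 °C; then PPh3, rt
Reagents that add atoms: carbon tetrabromide, BrC(Br)(Br)Br; triphenylphosphine, c1ccc(cc1)P(c1ccccc1)c1ccccc1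
Why: Appel bromination of the primary allylic alcohol and SN2 quaternisation of triphenylphosphine in one flask under neutral conditions that spare the silyl ether and the bridging ether.

Step 18
Reactants: 28 [(2E,4E)-3-methyl-5-{(1S,4R,6R)-2,2,6-trimethyl-6-[(triethylsilyl)oxy]-7-oxabicyclo[2.2.1]heptan-1-yl}penta-2,4-dien-1-yl]triphenylphosphonium bromide; 29 (2E,4E,6E)-2,7-dimethylocta-2,4,6-trienedial
Product: 30 (2E,4E,6E,8E,10E,12E)-2,7,11-trimethyl-13-{(1S,4R,6R)-2,2,6-trimethyl-6-[(triethylsilyl)oxy]-7-oxabicyclo[2.2.1]heptan-1-yl}trideca-2,4,6,8,10,12-hexaenal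
Conditions: 29 (3 equiv), NaOMe, MeOH/CH2Cl2, 0 °C → rt; then n-heptane, 90 °C
Reagents that add atoms: none
Why: Wittig olefination of the semi-stabilised ylide with an excess of the symmetrical dialdehyde should give the mono-adduct, and thermal equilibration converts the hindered (11Z) isomer into the all-E polyene.

Step 19
Reactants: 16 [(2E,4E)-5-{(1S,2S,4R)-1-[(tert-butyldimethylsilyl)oxy]-2,6,6-trimethyl-2,4-bis[(triethylsilyl)oxy]cyclohexyl}-3-methylpenta-2,4-dien-1-yl]triphenylphosphonium bromide; 30 (2E,4E,6E,8E,10E,12E)-2,7,11-trimethyl-13-{(1S,4R,6R)-2,2,6-trimethyl-6-[(triethylsilyl)oxy]-7-oxabicyclo[2.2.1]heptan-1-yl}trideca-2,4,6,8,10,12-hexaenal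
Product: 31 (all-E)-(3R,5R,6S,3'R,5'S,6'S)-6'-[(tert-butyldimethylsilyl)oxy]-3,6-epoxy-5,3',5'-tris[(triethylsilyl)oxy]-5,6,5',6'-tetrahydro-β,β-carotene
Conditions: 16, NaN(SiMe3)2, THF, −78 °C; then 30, −78 °C → rt; then n-heptane, 90 °C
Reagents that add atoms: none
Why: The second Wittig olefination joins the two halves at C11'=C12' and is again followed by thermal Z to E isomerisation.

Step 20
Reactants: 31 (all-E)-(3R,5R,6S,3'R,5'S,6'S)-6'-[(tert-butyldimethylsilyl)oxy]-3,6-epoxy-5,3',5'-tris[(triethylsilyl)oxy]-5,6,5',6'-tetrahydro-β,β-carotene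
Product: 32 (all-E)-(3R,5R,6S,3'R,5'S,6'S)-3,6-epoxy-5,6,5',6'-tetrahydro-β,β-carotene-5,3',5',6'-tetrol
Conditions: Bu4NF, THF, 0 → 40 °C
Reagents that add atoms: none
Why: Fluoride-mediated desilylation removes the three triethylsilyl ethers and the tertiary tert-butyldimethylsilyl ether under non-acidic conditions that should not ionise the tertiary allylic C6' alcohol.

**Compound list**

1 | methyl 2,2-dimethoxyacetate | COC(OC)C(=O)OC | starting material
2 | 1,1-dimethoxy-3-methylbutan-2-one | COC(OC)C(=O)C(C)C | intermediate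
3 | tert-butyl[(1,1-dimethoxy-3-methylbut-2-en-2-yl)oxy]dimethylsilane | COC(OC)C(O[Si](C)(C)C(C)(C)C)=C(C)C | intermediate
4 | pentane-2,4-dione (acetylacetone) | CC(=O)CC(C)=O | starting material
5 | 1-{3-[(tert-butyldimethylsilyl)oxy]-3-(dimethoxymethyl)-2-hydroxy-2,4,4-trimethylcyclobutyl}ethan-1-one (cyclobutanol photoadduct, mixture of stereoisomers) | CC(=O)C1C(C)(O)C(O[Si](C)(C)C(C)(C)C)(C(OC)OC)C1(C)C | intermediate (not isolated)
6 | rac-3-[(tert-butyldimethylsilyl)oxy]-3-(dimethoxymethyl)-4,4-dimethylheptane-2,6-dione | CC(=O)C(O[Si](C)(C)C(C)(C)C)(C(OC)OC)C(C)(C)CC(C)=O | intermediate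
7 | rac-(3S,4S)-4-[(tert-butyldimethylsilyl)oxy]-4-(dimethoxymethyl)-3-hydroxy-3,5,5-trimethylcyclohexan-1-one (racemate, (3S,4S) enantiomer drawn) | COC(OC)[C@]1(O[Si](C)(C)C(C)(C)C)C(C)(C)CC(=O)C[C@]1(C)O | intermediate
8 | (1S,3R,6S)-6-[(tert-butyldimethylsilyl)oxy]-6-(dimethoxymethyl)-1,5,5-trimethylcyclohexane-1,3-diol | COC(OC)[C@]1(O[Si](C)(C)C(C)(C)C)C(C)(C)C[C@@H](O)C[C@]1(C)O | intermediate
9 | (1R,3S,6R)-6-[(tert-butyldimethylsilyl)oxy]-6-(dimethoxymethyl)-1,5,5-trimethylcyclohexane-1,3-diol | COC(OC)[C@@]1(O[Si](C)(C)C(C)(C)C)C(C)(C)C[C@H](O)C[C@@]1(C)O | intermediate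
10 | (1S,2S,4R)-1-[(tert-butyldimethylsilyl)oxy]-2,4-dihydroxy-2,6,6-trimethylcyclohexane-1-carbaldehyde | O=C[C@]1(O[Si](C)(C)C(C)(C)C)C(C)(C)C[C@@H](O)C[C@]1(C)O | intermediate
11 | (1S,2S,4R)-1-[(tert-butyldimethylsilyl)oxy]-2,6,6-trimethyl-2,4-bis[(triethylsilyl)oxy]cyclohexane-1-carbaldehyde | O=C[C@]1(O[Si](C)(C)C(C)(C)C)C(C)(C)C[C@@H](O[Si](CC)(CC)CC)C[C@]1(C)O[Si](CC)(CC)CC | intermediate
12 | ethyl (2E)-4-(diethoxyphosphoryl)-3-methylbut-2-enoate (triethyl 3-methyl-4-phosphonocrotonate) | CCOC(=O)/C=C(\C)CP(=O)(OCC)OCC | starting material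
13 | ethyl (2E,4E)-5-{(1S,2S,4R)-1-[(tert-butyldimethylsilyl)oxy]-2,6,6-trimethyl-2,4-bis[(triethylsilyl)oxy]cyclohexyl}-3-methylpenta-2,4-dienoate | CCOC(=O)/C=C(C)/C=C/[C@]1(O[Si](C)(C)C(C)(C)C)C(C)(C)C[C@@H](O[Si](CC)(CC)CC)C[C@]1(C)O[Si](CC)(CC)CC | intermediate
14 | (2E,4E)-5-{(1S,2S,4R)-1-[(tert-butyldimethylsilyl)oxy]-2,6,6-trimethyl-2,4-bis[(triethylsilyl)oxy]cyclohexyl}-3-methylpenta-2,4-dien-1-ol | OC/C=C(C)/C=C/[C@]1(O[Si](C)(C)C(C)(C)C)C(C)(C)C[C@@H](O[Si](CC)(CC)CC)C[C@]1(C)O[Si](CC)(CC)CC | intermediate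
15 | {[(1S,2S,4R)-1-[(1E,3E)-5-bromo-3-methylpenta-1,3-dien-1-yl]-2,6,6-trimethyl-2,4-bis[(triethylsilyl)oxy]cyclohexyl]oxy}(tert-butyl)dimethylsilane | BrC/C=C(C)/C=C/[C@]1(O[Si](C)(C)C(C)(C)C)C(C)(C)C[C@@H](O[Si](CC)(CC)CC)C[C@]1(C)O[Si](CC)(CC)CC | intermediate (not isolated)
16 | [(2E,4E)-5-{(1S,2S,4R)-1-[(tert-butyldimethylsilyl)oxy]-2,6,6-trimethyl-2,4-bis[(triethylsilyl)oxy]cyclohexyl}-3-methylpenta-2,4-dien-1-yl]triphenylphosphonium bromide | [Br-].c1ccccc1[P+](c1ccccc1)(c1ccccc1)C/C=C(C)/C=C/[C@]1(O[Si](C)(C)C(C)(C)C)C(C)(C)C[C@@H](O[Si](CC)(CC)CC)C[C@]1(C)O[Si](CC)(CC)CC | intermediate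
17 | (1R,2R,4S)-1-(dimethoxymethyl)-2,6,6-trimethylcyclohexane-1,2,4-triol | COC(OC)[C@@]1(O)C(C)(C)C[C@H](O)C[C@@]1(C)O | intermediate
18 | (1R,2R,4S)-1,2,4-trihydroxy-2,6,6-trimethylcyclohexane-1-carbaldehyde | O=C[C@@]1(O)C(C)(C)C[C@H](O)C[C@@]1(C)O | intermediate (not isolated)
19 | (2R,4S)-2,4-dihydroxy-2,6,6-trimethylcyclohexan-1-one | O=C1C(C)(C)C[C@H](O)C[C@@]1(C)O | intermediate
20 | (1S,3R)-3-hydroxy-3,5,5-trimethyl-4-oxocyclohexyl 4-methylbenzenesulfonate | O=C1C(C)(C)C[C@H](OS(=O)(=O)c2ccc(C)cc2)C[C@@]1(C)O | intermediate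
21 | (1S,3R)-3,5,5-trimethyl-4-oxo-3-[(triethylsilyl)oxy]cyclohexyl 4-methylbenzenesulfonate | O=C1C(C)(C)C[C@H](OS(=O)(=O)c2ccc(C)cc2)C[C@@]1(C)O[Si](CC)(CC)CC | intermediate
22 | (2E)-3-methylpent-2-en-4-yn-1-ol | C#C/C(C)=C/CO | starting material
23 | (2E,4E)-3-methyl-5-(tributylstannyl)penta-2,4-dien-1-ol | CCCC[Sn](CCCC)(CCCC)/C=C/C(C)=C/CO | intermediate
24 | lithium (2E,4E)-5-lithio-3-methylpenta-2,4-dien-1-olate | [Li]/C=C/C(C)=C/C[O-].[Li+] | intermediate (not isolated)
25 | dilithium alkoxide of (1S,3R,4S)-4-hydroxy-4-[(1E,3E)-5-hydroxy-3-methylpenta-1,3-dien-1-yl]-3,5,5-trimethyl-3-[(triethylsilyl)oxy]cyclohexyl 4-methylbenzenesulfonate | [Li+].[Li+].[O-]C/C=C(C)/C=C/[C@]1([O-])C(C)(C)C[C@H](OS(=O)(=O)c2ccc(C)cc2)C[C@@]1(C)O[Si](CC)(CC)CC | intermediate (not isolated)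
26 | (2E,4E)-3-methyl-5-{(1S,4R,6R)-2,2,6-trimethyl-6-[(triethylsilyl)oxy]-7-oxabicyclo[2.2.1]heptan-1-yl}penta-2,4-dien-1-ol | OC/C=C(C)/C=C/[C@]12O[C@H](CC1(C)C)C[C@@]2(C)O[Si](CC)(CC)CC | intermediate
27 | {[(1S,4R,6R)-1-[(1E,3E)-5-bromo-3-methylpenta-1,3-dien-1-yl]-2,2,6-trimethyl-7-oxabicyclo[2.2.1]heptan-6-yl]oxy}triethylsilane | BrC/C=C(C)/C=C/[C@]12O[C@H](CC1(C)C)C[C@@]2(C)O[Si](CC)(CC)CC | intermediate (not isolated)
28 | [(2E,4E)-3-methyl-5-{(1S,4R,6R)-2,2,6-trimethyl-6-[(triethylsilyl)oxy]-7-oxabicyclo[2.2.1]heptan-1-yl}penta-2,4-dien-1-yl]triphenylphosphonium bromide | [Br-].c1ccccc1[P+](c1ccccc1)(c1ccccc1)C/C=C(C)/C=C/[C@]12O[C@H](CC1(C)C)C[C@@]2(C)O[Si](CC)(CC)CC | intermediate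
29 | (2E,4E,6E)-2,7-dimethylocta-2,4,6-trienedial | O=C/C(C)=C/C=C/C=C(C)/C=O | starting material
30 | (2E,4E,6E,8E,10E,12E)-2,7,11-trimethyl-13-{(1S,4R,6R)-2,2,6-trimethyl-6-[(triethylsilyl)oxy]-7-oxabicyclo[2.2.1]heptan-1-yl}trideca-2,4,6,8,10,12-hexaenal | CC(/C=C/C=C(C)/C=C/[C@]12O[C@H](CC1(C)C)C[C@@]2(C)O[Si](CC)(CC)CC)=C\C=C\C=C(C)\C=O | intermediate
31 | (all-E)-(3R,5R,6S,3'R,5'S,6'S)-6'-[(tert-butyldimethylsilyl)oxy]-3,6-epoxy-5,3',5'-tris[(triethylsilyl)oxy]-5,6,5',6'-tetrahydro-β,β-carotene | CC(/C=C/C=C(C)/C=C/[C@]12O[C@H](CC1(C)C)C[C@@]2(C)O[Si](CC)(CC)CC)=C\C=C\C=C(C)\C=C\C=C(C)\C=C\[C@]1(O[Si](C)(C)C(C)(C)C)C(C)(C)C[C@@H](O[Si](CC)(CC)CC)C[C@]1(C)O[Si](CC)(CC)CC | intermediate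
32 | (all-E)-(3R,5R,6S,3'R,5'S,6'S)-3,6-epoxy-5,6,5',6'-tetrahydro-β,β-carotene-5,3',5',6'-tetrol | CC(/C=C/C=C(C)/C=C/[C@]12O[C@H](CC1(C)C)C[C@@]2(C)O)=C\C=C\C=C(C)\C=C\C=C(C)\C=C\[C@]1(O)C(C)(C)C[C@@H](O)C[C@]1(C)O | target

**Step count and risks**

Total step count: 20.
Longest linear sequence: 14 steps (steps 1–5, 11–14, 16–20).

Steps most likely to fail:

Step 3. The photocycloaddition may take the head-to-head orientation, the congested 1,4-biradical may revert instead of closing, or the diketone may be photolysed further. The fallback sets out from 2 and comes back at 6, and makes the two bonds one after the other by polar chemistry. The lithium enolate of 2 (LiN(i-Pr)2, THF, −78 °C) is alkylated at the isopropyl carbon with 3-bromo-2-methylprop-1-ene to give 1,1-dimethoxy-3,3,5-trimethylhex-5-en-2-one F1. 1-Ethoxyvinyllithium, an acetyl anion equivalent, adds to the ketone to give 3-(dimethoxymethyl)-2-ethoxy-4,4,6-trimethylhepta-1,6-dien-3-ol F2. Dilute aqueous HCl hydrolyses the enol ether to 3-(dimethoxymethyl)-3-hydroxy-4,4,6-trimethylhept-6-en-2-one F3, and TBSOTf with 2,6-lutidine gives 3-[(tert-butyldimethylsilyl)oxy]-3-(dimethoxymethyl)-4,4,6-trimethylhept-6-en-2-one F4. Ozonolysis of the 1,1-disubstituted alkene (O3, then Me2S) unveils the second methyl ketone and gives 6.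

Step 16. The organolithium may attack the sulfonate instead of the ketone, or the lithium alkoxide may fail to displace the sulfonate and elimination may take over. The fallback sets out from 21 and comes back at 26; it separates addition from ring closure and builds the diene afterwards by cross-coupling. The small, weakly basic cerium acetylide from ethynyltrimethylsilane (n-BuLi, CeCl3, THF, −78 °C) adds to 21, and a cold quench gives (1S,3R,4R)-4-hydroxy-3,5,5-trimethyl-3-[(triethylsilyl)oxy]-4-[(trimethylsilyl)ethynyl]cyclohexyl 4-methylbenzenesulfonate F6. KN(SiMe3)2 with 18-crown-6 then closes the ether to trimethyl({(1R,4R,6R)-2,2,6-trimethyl-6-[(triethylsilyl)oxy]-7-oxabicyclo[2.2.1]heptan-1-yl}ethynyl)silane F7. K2CO3 in MeOH frees (1R,4R,6R)-1-ethynyl-2,2,6-trimethyl-6-[(triethylsilyl)oxy]-7-oxabicyclo[2.2.1]heptane F8, and hydrostannation with Bu3SnH and PdCl2(PPh3)2 gives tributyl[(E)-2-{(1S,4R,6R)-2,2,6-trimethyl-6-[(triethylsilyl)oxy]-7-oxabicyclo[2.2.1]heptan-1-yl}ethenyl]stannane F9. Stille coupling with (2E)-3-iodobut-2-en-1-ol (Pd(PPh3)4, CuI, DMF) gives 26.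

Step 4. The ring may close with the opposite facial sense at C5' (loss of trans selectivity), or the ketol may dehydrate. The fallback sets out from 6 and comes back at 7; the nucleophile is preformed and the closure is run under chelation control. TMSOTf and Et3N (CH2Cl2, −78 °C) should silylate only the unhindered ketone to give the terminal silyl enol ether 3-[(tert-butyldimethylsilyl)oxy]-3-(dimethoxymethyl)-4,4-dimethyl-6-[(trimethylsilyl)oxy]hept-6-en-2-one F5. MgBr2·OEt2 (CH2Cl2, −78 °C) then promotes an intramolecular Mukaiyama aldol addition in which magnesium bridges the acceptor carbonyl and an acetal oxygen, so that the acetal arm is held syn to the carbonyl and the non-coordinating silyloxy group anti. Aqueous work-up gives 7.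

Further compounds
F1 | step 3 | 1,1-dimethoxy-3,3,5-trimethylhex-5-en-2-one | COC(OC)C(=O)C(C)(C)CC(C)=C
F2 | step 3 | rac-3-(dimethoxymethyl)-2-ethoxy-4,4,6-trimethylhepta-1,6-dien-3-ol | C=C(OCC)C(O)(C(OC)OC)C(C)(C)CC(C)=C
F3 | step 3 | rac-3-(dimethoxymethyl)-3-hydroxy-4,4,6-trimethylhept-6-en-2-one | CC(=O)C(O)(C(OC)OC)C(C)(C)CC(C)=C
F4 | step 3 | rac-3-[(tert-butyldimethylsilyl)oxy]-3-(dimethoxymethyl)-4,4,6-trimethylhept-6-en-2-one | CC(=O)C(O[Si](C)(C)C(C)(C)C)(C(OC)OC)C(C)(C)CC(C)=C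
F5 | step 4 | rac-3-[(tert-butyldimethylsilyl)oxy]-3-(dimethoxymethyl)-4,4-dimethyl-6-[(trimethylsilyl)oxy]hept-6-en-2-one | CC(=O)C(O[Si](C)(C)C(C)(C)C)(C(OC)OC)C(C)(C)CC(=C)O[Si](C)(C)C
F6 | step 16 | (1S,3R,4R)-4-hydroxy-3,5,5-trimethyl-3-[(triethylsilyl)oxy]-4-[(trimethylsilyl)ethynyl]cyclohexyl 4-methylbenzenesulfonate | C[Si](C)(C)C#C[C@]1(O)C(C)(C)C[C@H](OS(=O)(=O)c2ccc(C)cc2)C[C@@]1(C)O[Si](CC)(CC)CC
F7 | step 16 | trimethyl({(1R,4R,6R)-2,2,6-trimethyl-6-[(triethylsilyl)oxy]-7-oxabicyclo[2.2.1]heptan-1-yl}ethynyl)silane | C[Si](C)(C)C#C[C@]12O[C@H](CC1(C)C)C[C@@]2(C)O[Si](CC)(CC)CC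
F8 | step 16 | (1R,4R,6R)-1-ethynyl-2,2,6-trimethyl-6-[(triethylsilyl)oxy]-7-oxabicyclo[2.2.1]heptane | C#C[C@]12O[C@H](CC1(C)C)C[C@@]2(C)O[Si](CC)(CC)CC
F9 | step 16 | tributyl[(E)-2-{(1S,4R,6R)-2,2,6-trimethyl-6-[(triethylsilyl)oxy]-7-oxabicyclo[2.2.1]heptan-1-yl}ethenyl]stannane | CCCC[Sn](CCCC)(CCCC)/C=C/[C@]12O[C@H](CC1(C)C)C[C@@]2(C)O[Si](CC)(CC)CC
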